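**Retrosynthetic overview**
1. Ring C (δ-lactone, formed last): catalytic asymmetric carbonyl-ene reaction of the prenyl group of 13 with 3-methyl-2-oxobutanal, then lactonisation onto the ester on the same carbon.
2. Spiro carbon: convex-face prenylation of the bicyclic β-keto ester 11.
3. Ring B (cyclopentanone, formed second): Dieckmann closure of diester 9, which comes from oxidative cleavage of the disubstituted alkene of cyclohexa-1,4-diene 7 (six-to-five ring contraction), then hydrogenation.
4. Ring A (γ-lactone, formed first) and the quaternary methyl carbon: asymmetric Birch reductive methylation of the phthalide-derived chiral benzamide 4. All six arene carbons are kept and become C3a, C4, C5, C6, C6a and the ester carbon.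
5. Feedstocks: phthalic anhydride, MeMgBr, MeI, prenyl bromide, 3-methylbutan-2-one.

The enantiomer of auxiliary 3 that delivers the (7aR)-lactone 7 is used; the sense of induction for this ortho-alkoxide substrate is to be established on the first run.

**Step 1**
Reactants: 1 phthalic anhydride
Product: 2 3,3-dimethyl-2-benzofuran-1(3H)-one (3,3-dimethylphthalide)
Conditions: MeMgBr (2.2 equiv), THF, −20 → 0 °C; 2 M HCl
Reagents that add atoms: methylmagnesium bromide, C[Mg]Br
Why: Double Grignard addition to one anhydride carbonyl (the carboxylate formed after the first addition protects the other), and the hydroxy acid closes to the phthalide on acidification; no stereocentre.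

**Step 2**
Reactants: 2 3,3-dimethylphthalide; 3 2-(methoxymethyl)pyrrolidine of the handedness required for (7aR)-7
Product: 4 [2-(2-hydroxypropan-2-yl)phenyl][2-(methoxymethyl)pyrrolidin-1-yl]methanone
Conditions: AlMe3, 3, PhMe, 0 °C → rt; then 2, 80 °C; aq. potassium sodium tartrate
Reagents that add atoms: none
Why: Weinreb-type aminolysis, in which the dimethylaluminium amide opens the lactone and holds the product as its aluminium alkoxide, gives the ortho-substituted chiral benzamide with the auxiliary stereocentre unchanged.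

**Step 3**
Reactants: 4 hydroxy benzamide
Product: 7 (7aR)-3,3,7a-trimethyl-5,7a-dihydro-2-benzofuran-1(3H)-one, via dipotassium amide dienolate 5 (not isolated), via methylated diene hydroxy amide 6 (not isolated)
Conditions: KH, THF, 0 °C; K, NH3(l)/THF, t-BuOH (1 equiv), −78 °C; MeI, −78 °C; then TFA, CH2Cl2, 0 °C → rt
Reagents that add atoms: iodomethane, CI
Why: Schultz-type asymmetric Birch reduction–alkylation: the arene is reduced to the amide dienolate (the tertiary alkoxide resists benzylic C–O cleavage), MeI attacks the enolate face left open by the potassium-chelated methoxymethylpyrrolidine to set the quaternary C7a centre, and acid then ionises the tertiary allylic alcohol so that the amide oxygen closes the γ-lactone and the auxiliary is released.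

**Step 4**
Reactants: 7 diene lactone
Product: 9 methyl (3S,4E)-4-(3-methoxy-3-oxopropylidene)-3,5,5-trimethyl-2-oxooxolane-3-carboxylate, via diacid 8 (not isolated)
Conditions: RuCl3·3H2O (3 mol %), NaIO4 (4.1 equiv), MeCN/EtOAc/H2O, 0 °C; then TMSCHN2, PhMe/MeOH, 0 °C
Reagents that add atoms: sodium periodate, [Na+].[O-]I(=O)(=O)=O; (trimethylsilyl)diazomethane, C[Si](C)(C)C=[N+]=[N-]
Why: Sharpless RuO4 cleavage is sterically demanding and should cut the exposed cis-disubstituted C6=C7 bond to two acids while the trisubstituted C3a=C4 bond (flanked by two quaternary carbons, deactivated by the allylic lactone oxygen) survives; neutral esterification follows and the C7a centre is untouched.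

**Step 5**
Reactants: 9 diester
Product: 10 methyl (6aS)-3,3,6a-trimethyl-1,6-dioxo-3,5,6,6a-tetrahydro-1H-cyclopenta[c]furan-5-carboxylate
Conditions: KOtBu (2.1 equiv), THF, −20 → 0 °C; AcOH
Reagents that add atoms: none
Why: Dieckmann condensation: the CH2 that is both α to the ester and allylic attacks the cis-disposed ester on the quaternary carbon (5-exo-trig) and the stabilised β-keto ester enolate drives the six-to-five ring contraction; the ring-held allylic C–O bond lies in the nodal plane of the dienolate, so vinylogous elimination of the lactone is not expected.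

**Step 6**
Reactants: 10 unsaturated bicyclic β-keto ester
Product: 11 methyl (3aS,6aS)-3,3,6a-trimethyl-1,6-dioxohexahydro-1H-cyclopenta[c]furan-5-carboxylate
Conditions: H2 (4 atm), 5% Rh/Al2O3, EtOAc, rt
Reagents that add atoms: none
Why: Heterogeneous hydrogenation of the ring-fusion alkene (or its conjugated tautomer); a bicyclo[3.3.0] skeleton can only be cis-fused, so H is delivered to C3a on the face of the angular methyl (3aS), and rhodium is chosen to avoid hydrogenolysis of the allylic lactone C–O bond.

**Step 7**
Reactants: 11 bicyclic β-keto ester; 12 1-bromo-3-methylbut-2-ene (prenyl bromide)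
Product: 13 methyl (3aS,5R,6aS)-3,3,6a-trimethyl-5-(3-methylbut-2-en-1-yl)-1,6-dioxohexahydro-1H-cyclopenta[c]furan-5-carboxylate
Conditions: K2CO3, acetone, rt
Reagents that add atoms: none
Why: C-alkylation of the β-keto ester enolate on the convex face of the cis-fused bicycle, anti to the lactone ring and its inward-pointing methyl, which places the prenyl group on the face of the angular methyl and the ester on the lactone face (5R).

**Step 8**
Reactants: 14 3-methylbutan-2-one
Product: 15 3-methyl-2-oxobutanal (isopropylglyoxal)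
Conditions: SeO2, dioxane/H2O, reflux; distil (redistil from P2O5 before use)
Reagents that add atoms: selenium dioxide, O=[Se]=O
Why: Riley oxidation of the methyl group of a methyl ketone to the α-keto aldehyde; no stereocentre.

**Step 9**
Reactants: 13 prenylated β-keto ester; 15 3-methyl-2-oxobutanal
Product: 17 CNP0216954.1 [(3aS,5R,5'S,6'S,6aS)-3,3,6a-trimethyl-6'-(2-methylpropanoyl)-5'-(prop-1-en-2-yl)tetrahydrospiro[cyclopenta[c]furan-5,3'-oxane]-1,2',6-trione], via ene adduct 16 (not isolated)
Conditions: [Cu((S,S)-t-Bu-box)](SbF6)2 (10 mol %), 4 Å MS, CH2Cl2, 0 °C → rt; then CSA (5 mol %), PhMe, 50 °C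
Reagents that add atoms: none
Why: Catalytic asymmetric carbonyl-ene reaction (glyoxylate-ene type): the chelated keto aldehyde bonds through its formyl carbon to the prenyl CH and takes H from a methyl group to give the isopropenyl group, with the box ligand selecting the aldehyde face (S carbinol) and the chelated transition state expected to give the anti (2S,3S) adduct, whose hydroxyl then lactonises onto the neighbouring methyl ester.

**Compound list**
1 | phthalic anhydride | O=C1OC(=O)c2ccccc12 | starting material
2 | 3,3-dimethyl-2-benzofuran-1(3H)-one | CC1(C)OC(=O)c2ccccc12 | intermediate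
3 | 2-(methoxymethyl)pyrrolidine (one enantiomer; the SMILES of 3–6 omit its configuration) | COCC1CCCN1 | starting material
4 | [2-(2-hydroxypropan-2-yl)phenyl][2-(methoxymethyl)pyrrolidin-1-yl]methanone | COCC1CCCN1C(=O)c1ccccc1C(C)(C)O | intermediate
5 | dipotassium 2-[6-[[2-(methoxymethyl)pyrrolidin-1-yl](oxido)methylidene]cyclohexa-1,4-dien-1-yl]propan-2-olate (not isolated) | COCC1CCCN1C([O-])=C1C=CCC=C1C(C)(C)[O-].[K+].[K+] | intermediate
6 | [(1R)-2-(2-hydroxypropan-2-yl)-1-methylcyclohexa-2,5-dien-1-yl][2-(methoxymethyl)pyrrolidin-1-yl]methanone (not isolated) | COCC1CCCN1C(=O)[C@]2(C)C=CCC=C2C(C)(C)O | intermediate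
7 | (7aR)-3,3,7a-trimethyl-5,7a-dihydro-2-benzofuran-1(3H)-one | CC1(C)OC(=O)[C@]2(C)C=CCC=C12 | intermediate
8 | (3S,4E)-4-(2-carboxyethylidene)-3,5,5-trimethyl-2-oxooxolane-3-carboxylic acid (not isolated) | OC(=O)C/C=C1/C(C)(C)OC(=O)[C@]1(C)C(=O)O | intermediate
9 | methyl (3S,4E)-4-(3-methoxy-3-oxopropylidene)-3,5,5-trimethyl-2-oxooxolane-3-carboxylate | COC(=O)C/C=C1/C(C)(C)OC(=O)[C@]1(C)C(=O)OC | intermediate
10 | methyl (6aS)-3,3,6a-trimethyl-1,6-dioxo-3,5,6,6a-tetrahydro-1H-cyclopenta[c]furan-5-carboxylate (C5 epimers and enol tautomers) | COC(=O)C1C=C2C(C)(C)OC(=O)[C@]2(C)C1=O | intermediate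
11 | methyl (3aS,6aS)-3,3,6a-trimethyl-1,6-dioxohexahydro-1H-cyclopenta[c]furan-5-carboxylate (C5 epimers and enol) | COC(=O)C1C[C@@H]2C(C)(C)OC(=O)[C@]2(C)C1=O | intermediate
12 | 1-bromo-3-methylbut-2-ene | CC(C)=CCBr | starting material
13 | methyl (3aS,5R,6aS)-3,3,6a-trimethyl-5-(3-methylbut-2-en-1-yl)-1,6-dioxohexahydro-1H-cyclopenta[c]furan-5-carboxylate | CC(C)=CC[C@]1(C[C@@H]2C(C)(C)OC(=O)[C@]2(C)C1=O)C(=O)OC | intermediate
14 | 3-methylbutan-2-one | CC(C)C(C)=O | starting material
15 | 3-methyl-2-oxobutanal | CC(C)C(=O)C=O | intermediate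
16 | methyl (3aS,5R,6aS)-5-[(2S,3S)-3-hydroxy-5-methyl-4-oxo-2-(prop-1-en-2-yl)hexyl]-3,3,6a-trimethyl-1,6-dioxohexahydro-1H-cyclopenta[c]furan-5-carboxylate (not isolated) | C=C(C)[C@H](C[C@]1(C[C@@H]2C(C)(C)OC(=O)[C@]2(C)C1=O)C(=O)OC)[C@H](O)C(=O)C(C)C | intermediate
17 | CNP0216954.1 | C=C(C)[C@@H]1C[C@]2(C[C@@H]3C(C)(C)OC(=O)[C@]3(C)C2=O)C(=O)O[C@@H]1C(=O)C(C)C | target

**Step count**
Total: 9 steps. Longest linear sequence: 8 steps (steps 1–7 and 9); step 8 is a one-step side branch.

**Three steps most likely to fail, each with a fallback**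

Step 3. The risks are benzylic C–O hydrogenolysis of the ortho carbinol, and an unknown level and sense of induction with an ortho alkoxide on the Schultz amide. The fallback replaces auxiliary control by classical resolution. It sets out from 2: KOH opens the lactone to potassium 2-(2-hydroxypropan-2-yl)benzoate F1. Birch reductive methylation without auxiliary (K, NH3, t-BuOH; MeI) gives racemic potassium 2-(2-hydroxypropan-2-yl)-1-methylcyclohexa-2,5-diene-1-carboxylate F2. Salt exchange with enantiopure 1-phenylethylammonium chloride and fractional crystallisation gives 1-phenylethylammonium (1R)-2-(2-hydroxypropan-2-yl)-1-methylcyclohexa-2,5-diene-1-carboxylate F3 (which amine enantiomer crystallises with the wanted acid is empirical). TFA then closes the lactone and the route is rejoined at 7.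

Step 4. The risk is that RuO4 also attacks the trisubstituted alkene or the doubly allylic CH2. The fallback separates the cleavage into a sterically governed dihydroxylation and two mild oxidations. It sets out from 7: OsO4 (cat.) with N-methylmorpholine N-oxide dihydroxylates only the exposed cis-alkene to (7aS)-6,7-dihydroxy-3,3,7a-trimethyl-5,6,7,7a-tetrahydro-2-benzofuran-1(3H)-one F4. NaIO4 cleaves the glycol to (3S,4E)-3,5,5-trimethyl-2-oxo-4-(3-oxopropylidene)oxolane-3-carbaldehyde F5. NaClO2/NaH2PO4/2-methylbut-2-ene oxidises both formyl groups and the route is rejoined at 8.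

Step 9. The risks are: the anti selectivity and face selectivity of an alkyl glyoxal with a trisubstituted alkene are extrapolated from glyoxylate chemistry; a stepwise Prins pathway could be trapped by the ester; and the tricarbonyl substrate may bind the copper catalyst. The fallback forms the same C–C bond by an intramolecular radical cyclisation instead of an intermolecular ene reaction. It sets out from 11: DMAP-catalysed transesterification with 1-hydroxy-3-methylbutan-2-one (PhMe, reflux) gives 3-methyl-2-oxobutyl (3aS,6aS)-3,3,6a-trimethyl-1,6-dioxohexahydro-1H-cyclopenta[c]furan-5-carboxylate F6. Prenylation as in step 7 gives 3-methyl-2-oxobutyl (3aS,5R,6aS)-3,3,6a-trimethyl-5-(3-methylbut-2-en-1-yl)-1,6-dioxohexahydro-1H-cyclopenta[c]furan-5-carboxylate F7. Mn(OAc)3·2H2O and Cu(OAc)2·H2O in AcOH (60–80 °C) generate the α-acyloxy ketone radical, which closes 6-exo onto the prenyl CH; Cu(OAc)2 oxidises the tertiary radical to the isopropenyl group. The route is rejoined at 17, with diastereomers separated by chromatography if needed.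

**Further compounds**
F1 | step 3 | potassium 2-(2-hydroxypropan-2-yl)benzoate | CC(C)(O)c1ccccc1C(=O)[O-].[K+]
F2 | step 3 | racemic potassium 2-(2-hydroxypropan-2-yl)-1-methylcyclohexa-2,5-diene-1-carboxylate | CC(C)(O)C1=CCC=CC1(C)C(=O)[O-].[K+]
F3 | step 3 | 1-phenylethylammonium (1R)-2-(2-hydroxypropan-2-yl)-1-methylcyclohexa-2,5-diene-1-carboxylate (one amine enantiomer, whose configuration the SMILES omits) | CC(C)(O)C1=CCC=C[C@@]1(C)C(=O)[O-].CC([NH3+])c1ccccc1
F4 | step 4 | (7aS)-6,7-dihydroxy-3,3,7a-trimethyl-5,6,7,7a-tetrahydro-2-benzofuran-1(3H)-one (cis-diol, either face) | CC1(C)OC(=O)[C@]2(C)C(O)C(O)CC=C12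
F5 | step 4 | (3S,4E)-3,5,5-trimethyl-2-oxo-4-(3-oxopropylidene)oxolane-3-carbaldehyde | O=CC/C=C1/C(C)(C)OC(=O)[C@]1(C)C=O
F6 | step 9 | 3-methyl-2-oxobutyl (3aS,6aS)-3,3,6a-trimethyl-1,6-dioxohexahydro-1H-cyclopenta[c]furan-5-carboxylate | CC(C)C(=O)COC(=O)C1C[C@@H]2C(C)(C)OC(=O)[C@]2(C)C1=O
F7 | step 9 | 3-methyl-2-oxobutyl (3aS,5R,6aS)-3,3,6a-trimethyl-5-(3-methylbut-2-en-1-yl)-1,6-dioxohexahydro-1H-cyclopenta[c]furan-5-carboxylate | CC(C)C(=O)COC(=O)[C@]1(CC=C(C)C)C[C@@H]2C(C)(C)OC(=O)[C@]2(C)C1=O
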